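The runs come from a simulation with made-up constants; scatter was added.

The pitfall in this flask is to read the stalled substrate as the end of the reaction, when the target goes on falling.

common to all: substrate 37 mM; reagent 29.6 mM

|  | remark | time |
|---|---|---|
| Thursday's | the very flask that is asked about, followed so far |  |
| flask |  | 8.0 d |

Thursday's run (percent of the substrate charged)

| time / d | target / % | substrate / % |
|---|---|---|
| 1.67 | 29.9 | 26.1 |
| 3.00 | 24.3 | 24.5 |
| 5.00 | 18.1 | 24.2 |
| 6.00 | 15.7 | 22.9 |

(scatter of a reading: 0.3 percentage points)

- alder: at 8.0 d add reagent, 50.0% of the amount charged, then wait 4.0 d
- birch: change nothing and wait 4.0 d more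
- cedar: at 8.0 d take out 90% of the target then present, then wait 4.0 d
- ash: at 8.0 d add substrate, 50.0% of the amount charged, then wait 4.0 d

- target taken out counts as made
- additions bring no volume worth counting

- target, in percent of the substrate first charged, at 8.0 d
- the remedy with the largest gain of target, or "none" below 2 percentage points (alder / birch / cedar / ash / none)
- target present, with what was taken out counted in, in percent of the substrate first charged, after birch
- target present, with what was taken out counted in, in percent of the substrate first charged, after ash

I ask first for the end state. Reagent is charged at 80.0% of the substrate, so it is the limiting reagent: in this flask substrate can fall no lower than 20.0%, and the reagent left, in percent of the substrate charged, is the substrate reading minus 20.0%.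

Then I climb the ladder of times. Fastest is the first attack: by 1.67 d substrate reads 26.1%, and target holds 40.5% of what has gone, the rest sitting in something unread. Next comes the exchange: c(target)/(c(substrate)·c(reagent)) reads 508 L mol⁻¹ at the first reading and 639 L mol⁻¹ at the last, roughly level given the scatter on so small a reagent figure, so I take target to follow that product in a steady ratio, without reading the ratio as an equilibrium constant. Slowest is the drain, a pseudo-first-order decay of target: the drain constant λ, the logarithmic slope of target between those two readings, is 0.149 d⁻¹, a half-life of 4.66 d.

So I expect 11.7% at 8.0 d, and waiting multiplies by 0.552, giving 6.46% after birch. My rule for a disturbed flask is that 40.5% of what the limiting partner can still give joins the target, and the sum then drains. With about 2.90% of reagent, ash gives 7.11%. Alder adds 40.0% of reagent, more than the substrate, so substrate limits and the gain is −0.12 percentage points. Cedar banks 90% of the target and gains 0.12 points. Both gains stay below 2 points, so I commit to none.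

The forecast gives 11.7%, 6.5% and 6.4% and names cedar, saying “Cedar narrowly beats alder”. The flask gives 11.8%, 6.63% and 6.86%, with gains of 0.23 points for alder and 0.12 points for cedar, so the answer is none.

    substrate + reagent → isomer of the product (k = 0.00110 L mol⁻¹ s⁻¹)
    substrate + reagent ⇌ target (K = 300 L mol⁻¹, k = 0.00110 L mol⁻¹ s⁻¹)

At 8.00 d the relaxation half-life of substrate + reagent and target, both ways together, is 0.578 d, shorter than the drain's 4.66 d. In that flask the backward rate then stands at 184% of the forward rate, so the exchange is not at equilibrium but running back, while the isomer of the product holds 65.7%.

For the neighbour read at 50 h, λ carried from the first reading gives 28.1%. The computed neighbour holds 27.8%.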